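22.7 parts of target for each part of catalyst charged: this turnover number, the target reached as a fraction of the starting material charged, divided by the catalyst charged as a fraction of the same charge, is what the teal run reads where it stalls, from its last two readings, each scattering by 1 percentage point.

| flask | starting material | second substrate | capture agent | free catalyst | remark | time |
|---|---|---|---|---|---|---|
| teal | 12 mM | 12 mM | 3.6 mM | 0.15 mM | run made earlier |  |
| ochre | 12 mM | 12 mM | 3.6 mM | 0.60 mM | run made earlier |  |
| flask | 12 mM | 12.0 mM | 3.60 mM | 0.30 mM |  | 20 h |

| run | time / h | target / % | starting material / % | trapped intermediate / % |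
|---|---|---|---|---|
| teal | 2.50 | 15.4 | 82.7 | 0.7 |
| teal | 5.00 | 23.9 | 75.1 | 0.1 |
| teal | 6.00 | 24.8 | 75.3 | 0 |
| teal | 10.0 | 25.9 | 73.8 | 1.7 |
| teal | 12.0 | 28.0 | 71.1 | 2.4 |
| teal | 15.0 | 28.8 | 72.1 | 1.3 |
| ochre | 0.833 | 28.2 | 70.8 | 4.8 |
| ochre | 2.50 | 59.8 | 34.8 | 4.0 |
| ochre | 5.00 | 79.5 | 15.5 | 2.8 |
| ochre | 6.00 | 85.5 | 10.8 | 3.0 |
| ochre | 10.0 | 93.0 | 4.0 | 2.9 |
| ochre | 12.0 | 93.9 | 1.7 | 5.0 |
| ochre | 15.0 | 97.0 | 1.6 | 3.8 |

(standard deviation of a reading: 1 percentage point)

- concentration of target at 20 h, in mM
- concentration of starting material at 20 h, in mM
- concentration of trapped intermediate at 20 h, in mM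

The catalyst in the teal run is 1.25% of the charge, and its trapped intermediate reads 1.3% at 15.0 h, so we take it that, with the capture agent at this charge, each catalyst makes this much target and then ends up trapped. The ochre run tests the rule: its catalyst, 5.00% of the charge, allows 114%, more than the charge, and it reads 97.0% target at 15.0 h.

Now our books for the flask. Its catalyst is 2.50% of the charge. Target takes 56.8%, trapped intermediate takes 2.50%, and 40.7% stays as starting material: 6.82 mM, 0.300 mM and 4.88 mM. The teal run had made 84.2% of the target of its last two readings by 5.00 h, and the flask has 20 h, so we close the books at 20 h.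

The forecast gives 10.5 mM target, 1.25 mM starting material and 0.25 mM trapped intermediate, taking the catalyst lost as “a fixed amount rather than a fraction”. That is more target than our books hold.

The flask gives 6.74 mM target, 4.96 mM starting material and 0.299 mM trapped intermediate.

    catalyst intermediate A + capture agent → trapped intermediate (k = 162 /M/min)
    catalyst intermediate A → free catalyst + target (k = 12.6 /min)
    catalyst intermediate B → free catalyst + second product (k = 0.334 /min)
    starting material + free catalyst ⇌ catalyst intermediate A (K = 30.4 /M, k = 34.7 /M/min)
    second substrate + free catalyst ⇌ catalyst intermediate B (K = 1100 /M, k = 53.7 /M/min)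

In the flask that is 22.5 parts of target per part of catalyst charged, with 99.7% of the catalyst trapped and 41.3% of the starting material still free at 20.0 h. The neighbour flask, like this one but charged with 48 mM of starting material, has catalyst at 0.625% of its charge, so the turnover number allows 14.2% of that charge as target, and it holds 14.1% at 20.0 h.

The data are simulated for an exercise.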